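## Retrosynthetic overview
1. The target comes from one acidic global deprotection of a heptaprotected adduct (four acetates on the flavanone half, three MOM ethers on the chalcone half).
2. The cyclohexene is the only ring built and is formed last. It is made by an intermolecular exo [4+2] cycloaddition that forms C3''–C4'' and C5''–C6'' between an (E)-dehydrogeranyl flavanone diene and a 2'-hydroxychalcone.
3. The diene comes from a Heck C6–C bond between 6-iodo-(2S)-steppogenin tetraacetate and β-myrcene. The chromanone ring and C2 are bought in (2S)-steppogenin.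
4. The dienophile comes from a Claisen–Schmidt condensation of MOM-protected 3-prenylresacetophenone with 2,4-bis(MOM)benzaldehyde.
5. All aromatic rings are bought, and C2 (S) is carried unchanged through non-basic or only weakly basic steps.

Assumption: (2S)-steppogenin (1), a plant flavanone sold by natural-product suppliers, is bought in high enantiomeric purity (checked by chiral HPLC and CD) and is the only source of chirality.

## Route

Step 1
Reactants: 1 (2S)-steppogenin [(2S)-5,7,2',4'-tetrahydroxyflavanone]
Product: 3 (2S)-6-iodosteppogenin 5,7,2',4'-tetraacetate, via 6-iodosteppogenin 2 (not isolated)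
Conditions: NIS (1.0 equiv), DMF, 0 °C → rt, dark, 3 h; then pyridine, Ac2O (8 equiv), DMAP (10 mol%), 0 °C → rt, 6 h
Reagents that add atoms: N-iodosuccinimide, O=C1CCC(=O)N1I; acetic anhydride, CC(=O)OC(C)=O
Why: This is an electrophilic aromatic iodination followed by O-acetylation in the same flask, in which neutral NIS attacks the phloroglucinol-type ring A of a 5,7-dihydroxyflavonoid at C6 (between the two hydroxyls) faster than the less activated resorcinol ring B, and the cold pyridine/DMAP acetylation caps all four phenols before iodine can migrate and without opening the chromanone, so the bought C2 stays S.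

Step 2
Reactants: 3 (2S)-6-iodosteppogenin tetraacetate; 4 β-myrcene (7-methyl-3-methyleneocta-1,6-diene, 3 equiv)
Product: 5 (2S)-6-[(1E)-7-methyl-3-methyleneocta-1,6-dienyl]steppogenin 5,7,2',4'-tetraacetate (diene)
Conditions: Pd2(dba)3 (2.5 mol%), P(t-Bu)3 (10 mol%), Cy2NMe (1.5 equiv), BHT (trace), dry 1,4-dioxane, 45 °C
Reagents that add atoms: none
Why: This is a Mizoroki–Heck reaction in which the arylpalladium iodide adds to the unsubstituted terminus of the monosubstituted vinyl group of 4 and loss of the benzylic β-hydrogen gives the conjugated (E)-1-aryl-1,3-diene, while the two esterified ortho oxygens and the dry medium shut off dihydrobenzofuran annulation and the hindered amine at 45 °C is too poor a kinetic base to start retro-oxa-Michael opening at C2.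

Step 3
Reactants: 6 2,4-dihydroxyacetophenone; 7 prenyl bromide (1-bromo-3-methylbut-2-ene)
Product: 8 2,4-dihydroxy-3-prenylacetophenone
Conditions: KOH (10% aq., 1.1 equiv), 0 °C → rt, 12 h
Reagents that add atoms: none
Why: This is a direct C-prenylation (C-alkylation of an ambident phenoxide) in which the resacetophenone anion in water reacts mainly at C3, the carbon between the two oxygens, in a modest (about 35%) one-step yield, and the O-prenyl and 5-prenyl isomers are removed by chromatography.

Step 4
Reactants: 8 2,4-dihydroxy-3-prenylacetophenone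
Product: 9 2-hydroxy-4-(methoxymethoxy)-3-prenylacetophenone
Conditions: MOMCl (1.2 equiv), K2CO3, acetone, rt
Reagents that add atoms: chloromethyl methyl ether (MOMCl), COCCl
Why: This is a Williamson-type etherification in which only the 4-OH reacts because the 2-OH is hydrogen-bonded to the ketone, which leaves exactly the chelated phenol that the cycloaddition needs.

Step 5
Reactants: 10 2,4-dihydroxybenzaldehyde
Product: 11 2,4-bis(methoxymethoxy)benzaldehyde
Conditions: NaH (2.5 equiv), MOMCl (2.5 equiv), DMF, 0 °C → rt
Reagents that add atoms: chloromethyl methyl ether (MOMCl), COCCl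
Why: This is a Williamson-type etherification through the sodium bis-phenoxide, which also caps the chelated 2-OH so that the aldehyde stays electrophilic in the basic condensation.

Step 6
Reactants: 9 2-hydroxy-4-(methoxymethoxy)-3-prenylacetophenone; 11 2,4-bis(methoxymethoxy)benzaldehyde
Product: 13 (E)-2'-hydroxy-2,4,4'-tris(methoxymethoxy)-3'-prenylchalcone, via aldol adduct 12 (not isolated)
Conditions: KOH (40% aq.), EtOH, 0 °C → rt, 36 h; then 1 M HCl to pH 6
Reagents that add atoms: none
Why: This is a Claisen–Schmidt condensation (aldol addition, then E1cB dehydration) in which the MOM ethers and the prenyl group are inert to KOH and the elimination gives only the conjugated E-enone.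

Step 7
Reactants: 5 diene (1.0 equiv); 13 chalcone (1.5 equiv)
Product: 14 all-trans (exo) adduct (2S,3''R,4''R,5''S), with 5,7,2',4'-tetraacetate on the flavanone half, three MOM ethers on the chalcone half and a free chelated OH
Conditions: Ag nanoparticles on SiO2 (from AgBF4 and n-Bu4NBH4, about 5 mol% Ag), CH2Cl2, 50 °C, sealed tube, dark, 48 h; flash chromatography (exo from endo), then normal-phase HPLC (facial isomers)
Reagents that add atoms: none
Why: This is a Diels–Alder cycloaddition of a 2'-hydroxychalcone activated on silver, in which the 1-aryl and 3-alkyl groups of the diene both direct the observed ortho/para regiochemistry, the E-enone fixes 4'',5''-trans and exo approach gives 3'',4''-trans, but C2 is too remote to bias the diene faces, so about equal amounts of two exo and two endo isomers are expected (wanted isomer roughly 15–20%), and because C2 is fixed as S these are diastereomers that separate on achiral phases and are assigned by CD.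

Step 8
Reactants: 14 protected all-trans adduct
Product: 15 target CNP0256494.1, (2S,3''R,4''R,5''S)
Conditions: HCl (0.5 M in MeOH), MeOH–THF 4:1, argon, rt → 35 °C, 4–8 h (HPLC control); solid NaHCO3 to pH 6; reversed-phase HPLC
Reagents that add atoms: none
Why: This is an acid-catalysed acetal exchange (MOM) and transesterification (aryl acetates) in one operation, where acid is used instead of base because phenoxide-forming media racemise C2 through the chalcone/quinone methide, dilute acid at 35 °C or below leaves the three trisubstituted alkenes untouched, and the all-equatorial C4'' has no more stable epimer.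

## Compound list
1 | (2S)-steppogenin | O=C1C[C@@H](c2ccc(O)cc2O)Oc2cc(O)cc(O)c12 | starting material
2 | (2S)-6-iodosteppogenin | O=C1C[C@@H](c2ccc(O)cc2O)Oc2cc(O)c(I)c(O)c12 | intermediate
3 | (2S)-6-iodosteppogenin 5,7,2',4'-tetraacetate | O=C1C[C@@H](c2ccc(OC(C)=O)cc2OC(C)=O)Oc2cc(OC(C)=O)c(I)c(OC(C)=O)c12 | intermediate
4 | β-myrcene | C=CC(=C)CCC=C(C)C | starting material
5 | (2S)-6-[(1E)-7-methyl-3-methyleneocta-1,6-dienyl]steppogenin tetraacetate | O=C1C[C@@H](c2ccc(OC(C)=O)cc2OC(C)=O)Oc2cc(OC(C)=O)c(/C=C/C(=C)CCC=C(C)C)c(OC(C)=O)c12 | intermediate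
6 | 2,4-dihydroxyacetophenone | CC(=O)c1ccc(O)cc1O | starting material
7 | prenyl bromide | CC(C)=CCBr | starting material
8 | 2,4-dihydroxy-3-prenylacetophenone | CC(=O)c1ccc(O)c(CC=C(C)C)c1O | intermediate
9 | 2-hydroxy-4-(methoxymethoxy)-3-prenylacetophenone | CC(=O)c1ccc(OCOC)c(CC=C(C)C)c1O | intermediate
10 | 2,4-dihydroxybenzaldehyde | O=Cc1ccc(O)cc1O | starting material
11 | 2,4-bis(methoxymethoxy)benzaldehyde | O=Cc1ccc(OCOC)cc1OCOC | intermediate
12 | aldol adduct (racemic β-hydroxy ketone) | CC(C)=CCc1c(OCOC)ccc(C(=O)CC(O)c2ccc(OCOC)cc2OCOC)c1O | intermediate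
13 | (E)-2'-hydroxy-2,4,4'-tris(methoxymethoxy)-3'-prenylchalcone | CC(C)=CCc1c(OCOC)ccc(C(=O)/C=C/c2ccc(OCOC)cc2OCOC)c1O | intermediate
14 | protected all-trans adduct (2S,3''R,4''R,5''S) | CC(C)=CCCC1=C[C@@H](c2c(OC(C)=O)cc3c(c2OC(C)=O)C(=O)C[C@@H](c2ccc(OC(C)=O)cc2OC(C)=O)O3)[C@H](C(=O)c2ccc(OCOC)c(CC=C(C)C)c2O)[C@@H](c2ccc(OCOC)cc2OCOC)C1 | intermediate
15 | CNP0256494.1 (2S,3''R,4''R,5''S) | CC(C)=CCCC1=C[C@@H](c2c(O)cc3c(c2O)C(=O)C[C@@H](c2ccc(O)cc2O)O3)[C@H](C(=O)c2ccc(O)c(CC=C(C)C)c2O)[C@@H](c2ccc(O)cc2O)C1 | target

## Count and risks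
Total steps: 8.
Longest linear sequence: 5 steps (6 → 8 → 9 → 13 → 14 → 15). The sequence from 1 is 4 steps.

**Step 7 (cycloaddition).**
- Risk: conversion may be slow with the twisted, ester-flanked diene, only about a quarter of the adduct mixture is the wanted isomer, and the two exo isomers may be hard to separate.
- Fallback: it sets out from 13 and comes back at 14. The dienophile is changed from the free chalcone on silver to a preformed, stoichiometric boron chelate.
- Compound 13 is stirred with B(OPh)3 and achiral 2,2'-biphenol (1.1 equiv each, 4 Å sieves, CH2Cl2, rt). This gives the tetracoordinate spiroborate chelate of the chalcone F5, whose enone is far more electrophilic.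
- Diene 5 is added at 0 °C → rt to give the spiroborate chelate of the adduct F6.
- A pH 7 aqueous work-up removes the boron and returns 14, with an exo/endo ratio independent of that on silver. The isomers are separated as before.

**Step 2 (Heck reaction with myrcene).**
- Risk: attack at the 1,1-disubstituted alkene, capture of the allylpalladium by a liberated phenol, or slow erosion at C2.
- Fallback: it sets out from 3 and comes back at 5. The C6–C bond is made by a base-free Stille coupling with a preformed dienyl metal.
- Bought 6-methylhept-5-en-2-one is enolised kinetically (LiN(i-Pr)2, THF, −78 °C) and trapped with PhNTf2. This gives 6-methylhepta-1,5-dien-2-yl triflate F3.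
- Mono-coupling of F3 with excess (E)-1,2-bis(tributylstannyl)ethene (Pd2(dba)3, AsPh3, NMP, rt → 40 °C) gives (E)-tributyl(7-methyl-3-methyleneocta-1,6-dienyl)stannane F4.
- F4 couples with 3 (Pd2(dba)3, AsPh3, CuI, DMF, 40 °C) to give 5 with the diene geometry and position already fixed.

**Step 1 (iodination of the unprotected flavanone).**
- Risk: competing iodination of ring B or at C8, and over-iodination.
- Fallback: it sets out from 1 and comes back at 3. Ring B is switched off before the halogenation.
- Ac2O (3.05 equiv) in pyridine at −10 → 0 °C acylates all but the chelated 5-OH and gives (2S)-steppogenin 7,2',4'-triacetate F1.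
- BnMe3N·ICl2 with CaCO3 (CH2Cl2–MeOH, rt) then iodinates ortho to the only free phenol. This gives (2S)-6-iodosteppogenin 7,2',4'-triacetate F2.
- Ac2O/DMAP caps the 5-OH to give 3.

Further compounds
F1 | step 1 | (2S)-steppogenin 7,2',4'-triacetate | O=C1C[C@@H](c2ccc(OC(C)=O)cc2OC(C)=O)Oc2cc(OC(C)=O)cc(O)c12
F2 | step 1 | (2S)-6-iodosteppogenin 7,2',4'-triacetate | O=C1C[C@@H](c2ccc(OC(C)=O)cc2OC(C)=O)Oc2cc(OC(C)=O)c(I)c(O)c12
F3 | step 2 | 6-methylhepta-1,5-dien-2-yl triflate | C=C(CCC=C(C)C)OS(=O)(=O)C(F)(F)F
F4 | step 2 | (E)-tributyl(7-methyl-3-methyleneocta-1,6-dienyl)stannane | CCCC[Sn](CCCC)(CCCC)/C=C/C(=C)CCC=C(C)C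
F5 | step 7 | spiroborate (2,2'-biphenolate) chelate of chalcone 13 | COCOc1ccc(/C=C/C2=[O+][B-]3(Oc4ccccc4-c4ccccc4O3)Oc3c2ccc(OCOC)c3CC=C(C)C)c(OCOC)c1
F6 | step 7 | spiroborate (2,2'-biphenolate) chelate of adduct 14 | CC(C)=CCCC1=C[C@@H](c2c(OC(C)=O)cc3c(c2OC(C)=O)C(=O)C[C@@H](c2ccc(OC(C)=O)cc2OC(C)=O)O3)[C@H](C2=[O+][B-]3(Oc4ccccc4-c4ccccc4O3)Oc3c2ccc(OCOC)c3CC=C(C)C)[C@@H](c2ccc(OCOC)cc2OCOC)C1
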